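**Retrosynthetic overview**

- Target 35 is traced back to the bis-arene 27 through global fluoride desilylation, iodine–lithium exchange with O→C acyl shift, O-acylation with (R)-2-methylbutanoyl chloride 30 and ring iodination.
- 27 is disconnected by a twofold Danheiser benzannulation into the skipped bis(siloxy)diyne 12 and two molecules of the 3-siloxy-2-prenylcyclobutenone 22. Ring A and ring B (the two benzene rings) are built in that one operation, one after the other, from open-chain alkyne carbons and a four-membered ring.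
- 12 comes from 6-methylheptanal 1 and two molecules of ethynyltrimethylsilane 2 (acetylide addition, Nicholas alkynylation, twofold acetylide oxidation/O-silylation). 22 comes from prenyl bromide 13, 2 and ketene.
- Feature on which the strategy rests: each benzene ring carries oxygen on three alternate carbons (C2′, C4′, C6′). The bridging methine sits on C1′ between two oxygen-bearing carbons, prenyl on C5′ between two others, and the acyl carbon C3′, between the last pair, is the one the annulation leaves as CH.

Key step: step 10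

Remark 1: the ring oxygen delivered by the cyclobutenone is carried as a triisopropylsilyl ether and not as an alkyl ether. An aryl alkyl ether beside a ketone that is already hydrogen-bonded to its other ortho hydroxyl resists chelation-controlled dealkylation under conditions the prenyl groups tolerate. All four silyl ethers then fall in one fluoride step.

Remark 2: the bridging carbon bears two identical aryl groups and is not a stereocentre. The only stereocentres are the two (R)-configured α-carbons of the acyl groups, taken from (R)-2-methylbutanoic acid 29, which is assumed, like 6-methylheptanal 1, to be purchasable.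

**Route**

Step 1
Reactants: 1 6-methylheptanal; 2 ethynyltrimethylsilane
Product: 4 rac-8-methyl-1-(trimethylsilyl)non-1-yn-3-ol, via lithium (trimethylsilyl)acetylide 3 (not isolated)
Conditions: 2, n-BuLi, THF, −78 °C; then 1, −78 → 0 °C; NH4Cl aq
Reagents that add atoms: none
Why: 1,2-addition of a lithium acetylide to an aldehyde at −78 °C outruns enolisation; the carbinol centre forms racemic, which is immaterial because it is later ionised and ends as the non-stereogenic bridge carbon.

Step 2
Reactants: 4 rac-8-methyl-1-(trimethylsilyl)non-1-yn-3-ol; 2 ethynyltrimethylsilane (source of the alkynylalane)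
Product: 7 hexacarbonyldicobalt complex of 3-(5-methylhexyl)-1,5-bis(trimethylsilyl)penta-1,4-diyne (cobalt on one alkyne; racemic), via cobalt complex 5 (not isolated), via alkynylalane 6 (not isolated)
Conditions: 4, Co2(CO)8, CH2Cl2, rt; BF3·OEt2, −78 °C; then Me2AlC≡CSiMe3 (from 2, Me3Al, Et3N 10 mol %, PhMe, 60 °C), −78 → 0 °C; NaHCO3 aq
Reagents that add atoms: dicobalt octacarbonyl Co2(CO)8, O=C=[Co](=C=O)(=C=O)(=C=O)[Co](=C=O)(=C=O)(=C=O)=C=O
Why: Nicholas reaction, in which the Co2(CO)6-stabilised propargylic cation released from 5 by BF3·OEt2 is attacked by the alkynylalane (made by amine-catalysed direct alumination of the terminal alkyne with Me3Al) only at the propargylic carbon, so the second alkyne is installed without allene formation.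

Step 3
Reactants: 7 hexacarbonyldicobalt complex of the bis(trimethylsilyl) diyne
Product: 8 3-(5-methylhexyl)-1,5-bis(trimethylsilyl)penta-1,4-diyne
Conditions: (NH4)2Ce(NO3)6, acetone, −78 → 0 °C
Reagents that add atoms: none
Why: oxidative decomplexation, in which the cerium salt oxidises the zerovalent cobalt cluster to divalent cobalt and frees the alkyne, while silylalkynes and the skipped diyne are inert to the cold oxidant.

Step 4
Reactants: 8 3-(5-methylhexyl)-1,5-bis(trimethylsilyl)penta-1,4-diyne
Product: 9 3-(5-methylhexyl)penta-1,4-diyne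
Conditions: TBAF, AcOH, THF, 0 °C
Reagents that add atoms: none
Why: fluoride-induced protodesilylation of both alkynyl–silicon bonds, with AcOH buffering so that the doubly propargylic C–H is not isomerised to an allene.

Step 5
Reactants: 9 3-(5-methylhexyl)penta-1,4-diyne
Product: 12 3-(5-methylhexyl)-1,5-bis(triisopropylsiloxy)penta-1,4-diyne, via dilithium bis-acetylide 10 (not isolated), via dilithium bis-ynolate 11 (not isolated)
Conditions: n-BuLi (2.05 equiv), THF, −78 °C; t-BuOOLi (from t-BuOOH, LiN(SiMe3)2), −78 → 0 °C; TIPSOTf, −78 → 0 °C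
Reagents that add atoms: tert-butyl hydroperoxide, CC(C)(C)OO; triisopropylsilyl triflate, CC(C)[Si](OS(=O)(=O)C(F)(F)F)(C(C)C)C(C)C
Why: electrophilic oxygenation of each lithium acetylide by lithium tert-butyl peroxide gives the lithium ynolate, which the bulky silyl triflate silylates on oxygen; terminal C–H lithiation at −78 °C is much faster than removal of the doubly propargylic hydrogen.

Step 6
Reactants: 2 ethynyltrimethylsilane; 13 1-bromo-3-methylbut-2-ene (prenyl bromide)
Product: 15 trimethyl(5-methylhex-4-en-1-ynyl)silane, via bromomagnesium (trimethylsilyl)acetylide 14 (not isolated)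
Conditions: 2, EtMgBr, THF, 0 °C → rt; then CuBr·SMe2 (5 mol %), 13, 0 °C → rt
Reagents that add atoms: none
Why: copper-catalysed coupling of an alkynyl Grignard reagent with a primary allylic bromide, in which the alkynylcopper species substitutes directly at the unhindered CH2 of prenyl bromide and gives the skipped enyne.

Step 7
Reactants: 15 trimethyl(5-methylhex-4-en-1-ynyl)silane
Product: 16 5-methylhex-4-en-1-yne
Conditions: K2CO3 (cat.), MeOH, rt; pentane extraction, careful distillation
Reagents that add atoms: none
Why: base-catalysed methanolysis of the alkynyl–silicon bond (protodesilylation), under which the skipped enyne is stable.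

Step 8
Reactants: 16 5-methylhex-4-en-1-yne
Product: 19 triisopropyl[(5-methylhex-4-en-1-ynyl)oxy]silane, via lithium acetylide 17 (not isolated), via lithium ynolate 18 (not isolated)
Conditions: n-BuLi, THF, −78 °C; t-BuOOLi (from t-BuOOH, LiN(SiMe3)2), −78 → 0 °C; TIPSOTf, −78 → 0 °C
Reagents that add atoms: tert-butyl hydroperoxide, CC(C)(C)OO; triisopropylsilyl triflate, CC(C)[Si](OS(=O)(=O)C(F)(F)F)(C(C)C)C(C)C
Why: the same acetylide oxidation to an ynolate and O-silylation as in step 5, here on a single terminal alkyne.

Step 9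
Reactants: 19 triisopropyl[(5-methylhex-4-en-1-ynyl)oxy]silane; 20 diketene
Product: 22 2-(3-methylbut-2-enyl)-3-(triisopropylsiloxy)cyclobut-2-en-1-one, via ketene 21 (not isolated)
Conditions: ketene stream (20, quartz tube, 550 °C, N2) into 19, MeCN, 0 °C → rt
Reagents that add atoms: none
Why: ketene–siloxyalkyne (2+2) cycloaddition, in which the nucleophilic prenyl-bearing alkyne carbon adds to the ketene carbonyl carbon and the siloxy carbon to the ketene CH2, the known route to 3-siloxycyclobutenones; ketene does not add to the unactivated trisubstituted alkene.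

Step 10
Reactants: 12 3-(5-methylhexyl)-1,5-bis(triisopropylsiloxy)penta-1,4-diyne; 22 2-(3-methylbut-2-enyl)-3-(triisopropylsiloxy)cyclobut-2-en-1-one (2.5 equiv)
Product: 27 1,1-bis[2-hydroxy-5-(3-methylbut-2-enyl)-4,6-bis(triisopropylsiloxy)phenyl]-6-methylheptane, via vinylketene 23 (not isolated), via vinylcyclobutenone 24 (not isolated), via dienylketene 25 (not isolated), via mono-arene 26 (not isolated)
Conditions: 22 (2.5 equiv) added in portions, PhMe, 90 °C; then 120 °C, sealed tube, Ar
Reagents that add atoms: none
Why: Proposed new method: on heating, 22 should open by four-electron electrocyclic cleavage of its C(=O)–CH2 bond to vinylketene 23, whose carbonyl carbon is attacked by the nucleophilic bridge-bearing carbon of one ynol ether of 12 while the siloxy carbon bonds to the prenyl-bearing ketene carbon, giving vinylcyclobutenone 24, which opens again to dienylketene 25. Each benzene ring is then closed by six-electron electrocyclisation of the dienylketene (ketene carbon onto the terminal CH2) and aromatised by tautomerisation of the cyclohexadienone, first to 26 and then, by the same sequence on the second alkyne, to 27. The closest known reaction type is the Danheiser benzannulation of a cyclobutenone with a trialkylsiloxyalkyne to a resorcinol monosilyl ether; a 3-siloxycyclobutenone partner and a twofold reaction on a skipped diyne have not been shown. No stereocentre is created, because the bridge carbon ends with two identical aryl groups. The step needs a single regiochemistry in each ketene–alkyne (2+2) addition, which the oxygen-polarised alkyne secures, and it needs the vinylketene to choose the ynol ether over the prenyl alkenes and the first-formed phenol, which the much higher nucleophilicity of the ynol ether and portionwise addition of 22 should secure. Dienylketene of the wrong double-bond geometry can re-close to 24 and is so funnelled into the productive isomer.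

Step 11
Reactants: 27 the bis-arene
Product: 28 1,1-bis[2-hydroxy-3-iodo-5-(3-methylbut-2-enyl)-4,6-bis(triisopropylsiloxy)phenyl]-6-methylheptane
Conditions: NIS (2.1 equiv), CH2Cl2, −40 → 0 °C, dark
Reagents that add atoms: N-iodosuccinimide, O=C1CCC(=O)N1I
Why: electrophilic aromatic iodination of each phenol at its only free ring carbon (ortho to OH, para to a siloxy group), a position far more nucleophilic than the trisubstituted alkenes, which also lack a neighbouring free hydroxyl for iodoetherification.

Step 12
Reactants: 29 (R)-2-methylbutanoic acid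
Product: 30 (R)-2-methylbutanoyl chloride
Conditions: (COCl)2, DMF (cat.), CH2Cl2, 0 °C → rt; used as a solution
Reagents that add atoms: oxalyl chloride, O=C(Cl)C(=O)Cl
Why: acid chloride formation through the chloroiminium species under base-free conditions, so that no ketene forms and the α-stereocentre keeps its R configuration.

Step 13
Reactants: 28 the bis-iodophenol; 30 (R)-2-methylbutanoyl chloride (2.5 equiv)
Product: 31 bis-ester, 1,1-bis{3-iodo-2-[(2R)-2-methylbutanoyloxy]-5-(3-methylbut-2-enyl)-4,6-bis(triisopropylsiloxy)phenyl}-6-methylheptane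
Conditions: 30 (2.5 equiv), pyridine, DMAP (cat.), CH2Cl2, 0 °C → rt
Reagents that add atoms: none
Why: DMAP-catalysed O-acylation of both hindered phenols, one acid chloride per ring, with pyridine too weak a base to convert the branched acid chloride into its ketene, so both R centres are carried through unchanged.

Step 14
Reactants: 31 the bis-ester
Product: 34 1,1-bis{2-hydroxy-3-[(2R)-2-methylbutanoyl]-5-(3-methylbut-2-enyl)-4,6-bis(triisopropylsiloxy)phenyl}-6-methylheptane, via bis-aryllithium 32 (not isolated), via dilithium bis-phenoxide 33 (not isolated)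
Conditions: t-BuLi (4.1 equiv), THF/Et2O, −100 → −78 °C; AcOH, −78 °C
Reagents that add atoms: none
Why: iodine–lithium exchange at −100 °C is faster than attack on or enolisation of the ester, and each ortho-lithio aryl ester then undergoes intramolecular 1,3 O→C acyl migration (anionic Fries rearrangement) to the lithium phenoxide ketone; the stereocentre is not involved, and the cold acidic quench guards it against enolisation.

Step 15
Reactants: 34 the bis(hydroxyaryl ketone)
Product: 35 target, 1,1-bis{2,4,6-trihydroxy-3-[(2R)-2-methylbutanoyl]-5-(3-methylbut-2-enyl)phenyl}-6-methylheptane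
Conditions: TBAF (4.5 equiv), AcOH, THF, 0 °C, Ar
Reagents that add atoms: none
Why: fluoride cleavage of four aryl silyl ethers, which leave as acyl-stabilised phenoxides, with AcOH buffering to protect the α-stereocentres and the prenylated phloroglucinol rings from base.

**Compound list**

1 | 6-methylheptanal | CC(C)CCCCC=O | starting material
2 | ethynyltrimethylsilane | C#C[Si](C)(C)C | starting material
3 | lithium (trimethylsilyl)acetylide | [Li]C#C[Si](C)(C)C | intermediate (not isolated)
4 | rac-8-methyl-1-(trimethylsilyl)non-1-yn-3-ol | CC(C)CCCCC(O)C#C[Si](C)(C)C | intermediate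
5 | hexacarbonyldicobalt complex of 4 (both alkyne carbons bridge the Co–Co bond) | CC(C)CCCCC(O)C12C3([Si](C)(C)C)[Co]1(=C=O)(=C=O)(=C=O)[Co]23(=C=O)(=C=O)=C=O | intermediate (not isolated)
6 | dimethyl[(trimethylsilyl)ethynyl]aluminium | C[Al](C)C#C[Si](C)(C)C | intermediate (not isolated)
7 | hexacarbonyldicobalt complex of 8 at one alkyne (racemic) | CC(C)CCCCC(C#C[Si](C)(C)C)C12C3([Si](C)(C)C)[Co]1(=C=O)(=C=O)(=C=O)[Co]23(=C=O)(=C=O)=C=O | intermediate
8 | 3-(5-methylhexyl)-1,5-bis(trimethylsilyl)penta-1,4-diyne | CC(C)CCCCC(C#C[Si](C)(C)C)C#C[Si](C)(C)C | intermediate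
9 | 3-(5-methylhexyl)penta-1,4-diyne | CC(C)CCCCC(C#C)C#C | intermediate
10 | 1,5-dilithio-3-(5-methylhexyl)penta-1,4-diyne | CC(C)CCCCC(C#C[Li])C#C[Li] | intermediate (not isolated)
11 | dilithium 3-(5-methylhexyl)penta-1,4-diyne-1,5-diolate | CC(C)CCCCC(C#CO[Li])C#CO[Li] | intermediate (not isolated)
12 | 3-(5-methylhexyl)-1,5-bis(triisopropylsiloxy)penta-1,4-diyne | CC(C)CCCCC(C#CO[Si](C(C)C)(C(C)C)C(C)C)C#CO[Si](C(C)C)(C(C)C)C(C)C | intermediate (key-step precursor)
13 | 1-bromo-3-methylbut-2-ene (prenyl bromide) | CC(C)=CCBr | starting material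
14 | bromo[(trimethylsilyl)ethynyl]magnesium | C[Si](C)(C)C#C[Mg]Br | intermediate (not isolated)
15 | trimethyl(5-methylhex-4-en-1-ynyl)silane | CC(C)=CCC#C[Si](C)(C)C | intermediate
16 | 5-methylhex-4-en-1-yne | CC(C)=CCC#C | intermediate
17 | (5-methylhex-4-en-1-ynyl)lithium | CC(C)=CCC#C[Li] | intermediate (not isolated)
18 | lithium 5-methylhex-4-en-1-yn-1-olate | CC(C)=CCC#CO[Li] | intermediate (not isolated)
19 | triisopropyl[(5-methylhex-4-en-1-ynyl)oxy]silane | CC(C)=CCC#CO[Si](C(C)C)(C(C)C)C(C)C | intermediate
20 | diketene (4-methylideneoxetan-2-one) | C=C1CC(=O)O1 | starting material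
21 | ketene | C=C=O | intermediate (not isolated)
22 | 2-(3-methylbut-2-enyl)-3-(triisopropylsiloxy)cyclobut-2-en-1-one | O=C1CC(O[Si](C(C)C)(C(C)C)C(C)C)=C1CC=C(C)C | intermediate (key-step precursor)
23 | 2-(3-methylbut-2-enyl)-3-(triisopropylsiloxy)buta-1,3-dien-1-one (vinylketene) | O=C=C(CC=C(C)C)C(=C)O[Si](C(C)C)(C(C)C)C(C)C | intermediate (not isolated)
24 | first (2+2) adduct, a 4-prenyl-3-siloxy-4-(1-siloxyvinyl)cyclobut-2-enone carrying the CH(5-methylhexyl)(siloxyethynyl) group on C2 (stereoisomer mixture) | O=C1C(C(CCCCC(C)C)C#CO[Si](C(C)C)(C(C)C)C(C)C)=C(O[Si](C(C)C)(C(C)C)C(C)C)C1(CC=C(C)C)C(=C)O[Si](C(C)C)(C(C)C)C(C)C | intermediate (not isolated)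
25 | dienylketene from ring opening of 24 | O=C=C(C(CCCCC(C)C)C#CO[Si](C(C)C)(C(C)C)C(C)C)C(O[Si](C(C)C)(C(C)C)C(C)C)=C(CC=C(C)C)C(=C)O[Si](C(C)C)(C(C)C)C(C)C | intermediate (not isolated)
26 | mono-arene, 2-[8-methyl-1-(triisopropylsiloxy)non-1-yn-3-yl]-4-(3-methylbut-2-enyl)-3,5-bis(triisopropylsiloxy)phenol (racemic) | CC(C)CCCCC(C#CO[Si](C(C)C)(C(C)C)C(C)C)c1c(O)cc(O[Si](C(C)C)(C(C)C)C(C)C)c(CC=C(C)C)c1O[Si](C(C)C)(C(C)C)C(C)C | intermediate (not isolated)
27 | 1,1-bis[2-hydroxy-5-(3-methylbut-2-enyl)-4,6-bis(triisopropylsiloxy)phenyl]-6-methylheptane | CC(C)CCCCC(c1c(O)cc(O[Si](C(C)C)(C(C)C)C(C)C)c(CC=C(C)C)c1O[Si](C(C)C)(C(C)C)C(C)C)c1c(O)cc(O[Si](C(C)C)(C(C)C)C(C)C)c(CC=C(C)C)c1O[Si](C(C)C)(C(C)C)C(C)C | intermediate (key-step product)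
28 | 1,1-bis[2-hydroxy-3-iodo-5-(3-methylbut-2-enyl)-4,6-bis(triisopropylsiloxy)phenyl]-6-methylheptane | CC(C)CCCCC(c1c(O)c(I)c(O[Si](C(C)C)(C(C)C)C(C)C)c(CC=C(C)C)c1O[Si](C(C)C)(C(C)C)C(C)C)c1c(O)c(I)c(O[Si](C(C)C)(C(C)C)C(C)C)c(CC=C(C)C)c1O[Si](C(C)C)(C(C)C)C(C)C | intermediate
29 | (R)-2-methylbutanoic acid | CC[C@@H](C)C(=O)O | starting material
30 | (R)-2-methylbutanoyl chloride | CC[C@@H](C)C(=O)Cl | intermediate
31 | 1,1-bis{3-iodo-2-[(2R)-2-methylbutanoyloxy]-5-(3-methylbut-2-enyl)-4,6-bis(triisopropylsiloxy)phenyl}-6-methylheptane | CC(C)CCCCC(c1c(OC(=O)[C@H](C)CC)c(I)c(O[Si](C(C)C)(C(C)C)C(C)C)c(CC=C(C)C)c1O[Si](C(C)C)(C(C)C)C(C)C)c1c(OC(=O)[C@H](C)CC)c(I)c(O[Si](C(C)C)(C(C)C)C(C)C)c(CC=C(C)C)c1O[Si](C(C)C)(C(C)C)C(C)C | intermediate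
32 | bis-aryllithium from 31 (lithium in place of each iodine) | CC(C)CCCCC(c1c(OC(=O)[C@H](C)CC)c([Li])c(O[Si](C(C)C)(C(C)C)C(C)C)c(CC=C(C)C)c1O[Si](C(C)C)(C(C)C)C(C)C)c1c(OC(=O)[C@H](C)CC)c([Li])c(O[Si](C(C)C)(C(C)C)C(C)C)c(CC=C(C)C)c1O[Si](C(C)C)(C(C)C)C(C)C | intermediate (not isolated)
33 | dilithium bis-phenoxide of 34 | CC(C)CCCCC(c1c(O[Li])c(C(=O)[C@H](C)CC)c(O[Si](C(C)C)(C(C)C)C(C)C)c(CC=C(C)C)c1O[Si](C(C)C)(C(C)C)C(C)C)c1c(O[Li])c(C(=O)[C@H](C)CC)c(O[Si](C(C)C)(C(C)C)C(C)C)c(CC=C(C)C)c1O[Si](C(C)C)(C(C)C)C(C)C | intermediate (not isolated)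
34 | 1,1-bis{2-hydroxy-3-[(2R)-2-methylbutanoyl]-5-(3-methylbut-2-enyl)-4,6-bis(triisopropylsiloxy)phenyl}-6-methylheptane | CC(C)CCCCC(c1c(O)c(C(=O)[C@H](C)CC)c(O[Si](C(C)C)(C(C)C)C(C)C)c(CC=C(C)C)c1O[Si](C(C)C)(C(C)C)C(C)C)c1c(O)c(C(=O)[C@H](C)CC)c(O[Si](C(C)C)(C(C)C)C(C)C)c(CC=C(C)C)c1O[Si](C(C)C)(C(C)C)C(C)C | intermediate
35 | 1,1-bis{2,4,6-trihydroxy-3-[(2R)-2-methylbutanoyl]-5-(3-methylbut-2-enyl)phenyl}-6-methylheptane (CNP0245910.1) | CC[C@@H](C)C(=O)c1c(O)c(CC=C(C)C)c(O)c(C(CCCCC(C)C)c2c(O)c(CC=C(C)C)c(O)c(C(=O)[C@H](C)CC)c2O)c1O | target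

**Step count**

Total steps: 15. Longest linear sequence: 10 steps (steps 1, 2, 3, 4, 5, 10, 11, 13, 14, 15).

**Steps most likely to fail**

1. Step 10 (twofold benzannulation).
   - What may go wrong: the donor-substituted cyclobutenone may open too slowly, so that the vinylketene dimerises before it is trapped.
   - After the first ring has formed, its new phenol may add across the remaining ynol ether or be acylated by vinylketene.
   - The crowding of two ortho-siloxy aryl groups on one methine may stop the second annulation.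
   - Fallback (known chemistry), setting out from 30, 13 and 1 and returning to the route at target 35: the bridge is made by aldehyde condensation of two complete monomers instead of by annulation. Commercial phloroglucinol would be C-acylated with 30 (AlCl3, PhNO2/CH2Cl2, Friedel–Crafts acylation) to (2R)-2-methyl-1-(2,4,6-trihydroxyphenyl)butan-1-one F1. This would be C-prenylated with 13 (aqueous KOH, 0 °C) to (2R)-2-methyl-1-[2,4,6-trihydroxy-3-(3-methylbut-2-enyl)phenyl]butan-1-one F2. Two equivalents of F2 would then be condensed with 1 at the single free ring carbon of each (NaOAc, AcOH, THF, 40 °C; hydroxyalkylation, ortho-quinone methide, conjugate addition of the second phloroglucinol) to give 35.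
   - The price is poor selectivity in the monoprenylation and possible erosion of configuration in the AlCl3 step.

2. Step 5 (twofold acetylide oxidation on the skipped diyne).
   - What may go wrong: base-induced prototropic shift of the doubly propargylic hydrogen (allene formation) during double lithiation, incomplete oxygen transfer to the second acetylide, or silylation on carbon giving a silylketene.
   - Fallback, setting out from 9 and returning at 11 (which is silylated as in step 5 to 12): the alkyne termini are oxidised through hypervalent iodine, so the diyne never meets a strong base while its terminal C–H bonds are free. Compound 9 and [hydroxy(tosyloxy)iodo]benzene (CHCl3, desiccant, rt) would give [3-(5-methylhexyl)penta-1,4-diyne-1,5-diyl]bis(phenyliodonium) ditosylate F3. CuOTf (cat.) in MeCN would convert it into 3-(5-methylhexyl)penta-1,4-diyne-1,5-diyl bis(4-methylbenzenesulfonate) F4. MeLi at −78 °C attacks sulfur and releases the bis-ynolate 11.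

3. Step 14 (iodine–lithium exchange and acyl shift).
   - What may go wrong: enolisation of the ester or of the product ketone with loss of the R configuration, protonation of the aryllithium before it reaches the carbonyl (plain deiodination), or migration of a neighbouring silyl group from oxygen to the lithiated carbon (retro-Brook rearrangement).
   - Fallback, setting out from 27 and returning at 34: the acyl group is moved by light instead of by an organolithium. Compound 27 would be O-acylated directly with 30 (pyridine, DMAP cat., CH2Cl2) to the iodine-free bis-ester 1,1-bis{2-[(2R)-2-methylbutanoyloxy]-5-(3-methylbut-2-enyl)-4,6-bis(triisopropylsiloxy)phenyl}-6-methylheptane F5. Irradiation (254 nm, cyclohexane, photo-Fries rearrangement) moves each acyl group to the only free ortho carbon, since the other ortho and the para position are blocked, and gives 34 without any base.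

**Further compounds**

F1 | step 10 | (2R)-2-methyl-1-(2,4,6-trihydroxyphenyl)butan-1-one | CC[C@@H](C)C(=O)c1c(O)cc(O)cc1O
F2 | step 10 | (2R)-2-methyl-1-[2,4,6-trihydroxy-3-(3-methylbut-2-enyl)phenyl]butan-1-one | CC[C@@H](C)C(=O)c1c(O)cc(O)c(CC=C(C)C)c1O
F3 | step 5 | [3-(5-methylhexyl)penta-1,4-diyne-1,5-diyl]bis(phenyliodonium) ditosylate | CC(C)CCCCC(C#C[I+]c1ccccc1)C#C[I+]c1ccccc1.Cc1ccc(cc1)S(=O)(=O)[O-].Cc1ccc(cc1)S(=O)(=O)[O-]
F4 | step 5 | 3-(5-methylhexyl)penta-1,4-diyne-1,5-diyl bis(4-methylbenzenesulfonate) | CC(C)CCCCC(C#COS(=O)(=O)c1ccc(C)cc1)C#COS(=O)(=O)c1ccc(C)cc1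
F5 | step 14 | 1,1-bis{2-[(2R)-2-methylbutanoyloxy]-5-(3-methylbut-2-enyl)-4,6-bis(triisopropylsiloxy)phenyl}-6-methylheptane | CC(C)CCCCC(c1c(OC(=O)[C@H](C)CC)cc(O[Si](C(C)C)(C(C)C)C(C)C)c(CC=C(C)C)c1O[Si](C(C)C)(C(C)C)C(C)C)c1c(OC(=O)[C@H](C)CC)cc(O[Si](C(C)C)(C(C)C)C(C)C)c(CC=C(C)C)c1O[Si](C(C)C)(C(C)C)C(C)C
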